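(The earlier runs and the new flask are simulated for an exercise, and the scatter is random.)

**Grey decision.** At 3.1 h, the last reading, the green run still holds 0.5213 M of substrate and has lost just 0.00540 M since 2.6 h. The grey run repeats the green substrate with half of the catalyst. The question is whether it turns enough substrate to be worth charging.

| flask | substrate | free catalyst | time |
|---|---|---|---|
| ochre | 0.250 M | 0.0200 M |  |
| violet | 0.150 M | 0.0200 M |  |
| green | 0.750 M | 0.0200 M |  |
| teal | 0.250 M | 0.0400 M |  |
| grey | 0.750 M | 0.0100 M | 3.1 h |

| run | time / h | [substrate] / M |
|---|---|---|
| ochre run | 0.52 | 0.2027 |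
| ochre run | 1.0 | 0.1719 |
| ochre run | 1.6 | 0.1517 |
| ochre run | 2.1 | 0.1396 |
| ochre run | 2.6 | 0.1345 |
| ochre run | 3.1 | 0.1313 |
| violet run | 0.52 | 0.1196 |
| violet run | 1.0 | 0.0980 |
| violet run | 1.6 | 0.0821 |
| violet run | 2.1 | 0.0772 |
| violet run | 2.6 | 0.0705 |
| violet run | 3.1 | 0.0668 |
| green run | 0.52 | 0.6484 |
| green run | 1.0 | 0.5850 |
| green run | 1.6 | 0.5425 |
| green run | 2.1 | 0.5315 |
| green run | 2.6 | 0.5267 |
| green run | 3.1 | 0.5213 |
| teal run | 0.52 | 0.1505 |
| teal run | 1.0 | 0.1086 |
| teal run | 1.6 | 0.0918 |
| teal run | 2.1 | 0.0852 |
| teal run | 2.6 | 0.0818 |
| teal run | 3.1 | 0.0793 |

(each reading ± 0.001 M)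

- order of the initial rate in [substrate], near the charge of the ochre run, the rate being that where two percent of its substrate are product (one fixed amount of product, the same in the runs compared)
- order of the initial rate in [free catalyst], near the charge of the ochre run, the rate being that where two percent of its substrate are product
- substrate in the grey run at 3.1 h, as a share of the substrate charged

- Overall: substrate -> product, with free catalyst as catalyst.
- Constant volume, constant temperature.
- Readings of a species count what is bound in complexes too.
- An order is taken over about fifteen percent of the charge, up and down.

**Burden rule.** The reckoning here assumes that free catalyst both makes product, at a rate following substrate, and dies, at a rate following product. Time and the level of free catalyst then cancel, and catalyst lost tracks one quantity, the burden: B = c(start)·ln(c(start)/c(now)) − (c(start) − c(now)), both of substrate.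

At 3.1 h, B is 0.0381 M in violet, 0.0423 M in ochre and 0.0441 M in green. These lie close together, though substrate charges run from 0.150 M to 0.750 M at one catalyst charge. Teal, with 0.0400 M of catalyst, reaches 0.116 M, more than green.

Teal and green give the burden carried per unit of catalyst, 3.61. These are readings, teal and green differ in substrate as well, and teal is still creeping. The line reaches zero burden near 0.00779 M of catalyst charged.

**The reckoning.** Grey's charge lies above that point, and its burden at stall comes to 0.00799 M. Inverting B gives 13.9% turned, or 86.1% of the substrate left. That is about 0.104 M of product, far above the scatter, so grey is charged. If early rate follows the same counted catalyst, its order near ochre is 1.64.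

**The forecast.** It reasons that “the catalyst is dying” and gives 82% left (range 79% to 85%), substrate order 0.8 and catalyst order 1.35. Its share left is lower than the reckoning here, and so is its catalyst order.

**Grey result.** Substrate stands at 87.1% of its charge at 3.1 h, above the forecast's range, the substrate order is 0.81 and the catalyst order is 1.6. The steps behind the readings are:

    free catalyst + substrate ⇌ catalyst-substrate complex, settled at all times (1.060 L mol⁻¹)
    catalyst-substrate complex → product + free catalyst (38.88 h⁻¹)
    free catalyst + product → spent catalyst + product (11.81 L mol⁻¹ h⁻¹)
    free catalyst + impurity → spent catalyst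

Grey's burden at that reading is 0.00682 M, which at 3.61 stands for 0.00189 M of catalyst lost to the product step. The violet run made half of its charge as product by 2.09 h, where its burden is 0.0290 M, which stands for 0.00803 M of catalyst lost to the product step.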